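**Retrosynthetic overview**

1. Sophoraisoflavone A comes from its tri-O-benzyl ether by cleavage of the three aryl benzyl ethers, with the chromene left in place.
2. The tribenzyl isoflavone is cut at C4–C4a, an intramolecular Friedel–Crafts acylation of a (Z)-3-aryloxy-2-arylacrylic acid that closes the pyranone ring C. The strategy rests on ring A, which carries O1 on C8a and oxygen on C5 and C7 (a phloroglucinol pattern): in the open aryl vinyl ether the two carbons ortho to O1 are equivalent, each is ortho and para to the other two oxygens, and whichever attacks becomes C4a.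
3. The acid comes from the enol tosylate of an α-formyl arylacetate and 3,5-bis(benzyloxy)phenol (O1–C2 bond by addition–elimination). The α-formyl ester comes from the chromene-8-carbaldehyde and ethyl diazoacetate by a 1,2-aryl shift.
4. The chromene aldehyde comes from the 1,1-dimethylpropargyl ether of 4-(benzyloxy)-2-hydroxybenzaldehyde by Claisen rearrangement and 6π electrocyclisation.
5. Ring order: ring A and the benzene ring of the chromene are bought; the dimethylpyran ring is formed in step 2 and the pyranone ring C last, in step 7.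

Key step: step 7

Remark on geometry: the enol tosylate, the aryl vinyl ether ester and the acid are drawn as Z isomers, which chelation-controlled tosylation and stereoretentive vinylic substitution should give. Any E isomer is carried along, because the acid chloride equilibrates under SnCl4 and only its Z form can close.

Remark on ring B: its two oxygens are told apart at the outset by the hydrogen bond of a 2,4-dioxygenated benzaldehyde, and the arylacetic carbon is then added by aryl migration. This avoids treating a benzofuranone, whose lactone methylene is acidic, with alkylating base.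

**Route**

Step 1
Reactants: 1 4-(benzyloxy)-2-hydroxybenzaldehyde; 2 3-chloro-3-methylbut-1-yne
Product: 3 4-(benzyloxy)-2-[(2-methylbut-3-yn-2-yl)oxy]benzaldehyde
Conditions: 2 (1.3 equiv), DBU, CuCl2·2H2O (1 mol %), MeCN, 0 °C to rt
Reagents that add atoms: none
Why: Copper-catalysed propargylic etherification of a phenol, in which DBU breaks the hydrogen bond to the aldehyde and the copper acetylide of the tertiary chloride ionises readily; the 4-oxygen is already a benzyl ether, so only the 2-oxygen can react.

Step 2
Reactants: 3 4-(benzyloxy)-2-[(2-methylbut-3-yn-2-yl)oxy]benzaldehyde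
Product: 5 5-(benzyloxy)-2,2-dimethyl-2H-chromene-8-carbaldehyde, via allenylphenol 4 (not isolated)
Conditions: PhNEt2, 180 °C
Reagents that add atoms: none
Why: Aromatic propargyl Claisen rearrangement to the only free ortho carbon (the other bears the formyl group), followed by 1,5-hydrogen shift of the allenylphenol and 6π oxa-electrocyclisation, a standard entry to 2,2-dimethylchromenes.

Step 3
Reactants: 5 5-(benzyloxy)-2,2-dimethyl-2H-chromene-8-carbaldehyde; 6 ethyl diazoacetate
Product: 7 ethyl (Z)-2-[5-(benzyloxy)-2,2-dimethyl-2H-chromen-8-yl]-3-hydroxyprop-2-enoate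
Conditions: 6 (1.3 equiv, slow addition), HBF4·OEt2 (10 mol %), CH2Cl2, −78 °C to rt
Reagents that add atoms: none
Why: Acid-catalysed addition of the diazo ester to the aldehyde and loss of N2 with 1,2-shift of the electron-rich aryl group (ortho and para oxygen) in preference to hydride, the known aryl-shift homologation of electron-rich benzaldehydes to 3-hydroxy-2-arylacrylates, which rest as the hydrogen-bonded Z enol.

Step 4
Reactants: 7 ethyl (Z)-2-[5-(benzyloxy)-2,2-dimethyl-2H-chromen-8-yl]-3-hydroxyprop-2-enoate
Product: 8 ethyl (Z)-2-[5-(benzyloxy)-2,2-dimethyl-2H-chromen-8-yl]-3-[(4-methylbenzenesulfonyl)oxy]prop-2-enoate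
Conditions: TsCl, TMEDA, LiCl, MeCN, 0 °C
Reagents that add atoms: 4-methylbenzenesulfonyl chloride, Cc1ccc(cc1)S(=O)(=O)Cl
Why: O-sulfonylation of the lithium-chelated enolate (stereoselective enol tosylation), which holds the tosyloxy group cis to the ester and turns the enol into a vinylogous mixed anhydride.

Step 5
Reactants: 8 ethyl (Z)-2-[5-(benzyloxy)-2,2-dimethyl-2H-chromen-8-yl]-3-[(4-methylbenzenesulfonyl)oxy]prop-2-enoate; 9 3,5-bis(benzyloxy)phenol
Product: 10 ethyl (Z)-3-[3,5-bis(benzyloxy)phenoxy]-2-[5-(benzyloxy)-2,2-dimethyl-2H-chromen-8-yl]prop-2-enoate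
Conditions: 9 (1.05 equiv), Cs2CO3, DMF, 0 °C to rt
Reagents that add atoms: none
Why: Nucleophilic vinylic substitution by addition–elimination of the phenoxide at the β-carbon of the β-tosyloxyacrylate, where the good leaving group departs from the ester-stabilised carbanion before it rotates, so the geometry should be retained.

Step 6
Reactants: 10 ethyl (Z)-3-[3,5-bis(benzyloxy)phenoxy]-2-[5-(benzyloxy)-2,2-dimethyl-2H-chromen-8-yl]prop-2-enoate
Product: 11 (Z)-3-[3,5-bis(benzyloxy)phenoxy]-2-[5-(benzyloxy)-2,2-dimethyl-2H-chromen-8-yl]prop-2-enoic acid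
Conditions: LiOH·H2O, THF/H2O (3:1), rt to 40 °C; then 1 M HCl to pH 3, 0 °C
Reagents that add atoms: lithium hydroxide, [Li+].[OH-]
Why: Ester saponification without alcohol co-solvent, so that no alkoxide can exchange the aryloxy group, and the carboxylate once formed resists conjugate attack; benzyl ethers and the chromene are stable to base.

Step 7
Reactants: 11 (Z)-3-[3,5-bis(benzyloxy)phenoxy]-2-[5-(benzyloxy)-2,2-dimethyl-2H-chromen-8-yl]prop-2-enoic acid
Product: 13 5,7-bis(benzyloxy)-3-[5-(benzyloxy)-2,2-dimethyl-2H-chromen-8-yl]-4H-chromen-4-one, via Z acid chloride 12 (not isolated)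
Conditions: 1-chloro-N,N,2-trimethylprop-1-en-1-amine (1.1 equiv), CH2Cl2, 0 °C to rt; then 2,6-di-tert-butyl-4-methylpyridine, SnCl4 (2.2 equiv), CH2Cl2, −78 to −20 °C
Reagents that add atoms: none
Why: The acid is turned under neutral conditions into acid chloride 12, a vinylogous aryl chloroformate, whose SnCl4 complex presents an acylium-like carbon (future C4) to the neighbouring carbon of ring A ortho to the vinyloxy oxygen (future C4a), and the arenium ion then gives its proton to the hindered pyridine. The closest known reaction type is the cyclisation of 3-aryloxyacrylic acids and their chlorides to chromones by intramolecular Friedel–Crafts acylation, applied here with an aryl group on the α-carbon. Ring C closes as a six-membered pyranone by a 6-exo-trig attack on the acyl carbon that forms the C4–C4a bond. No stereocentre is formed. The step needs site selectivity on ring A and a Z olefin: the two carbons ortho to the vinyloxy oxygen are equivalent by the symmetry of the 3,5-bis(benzyloxy)phenoxy ring and each is ortho and para to a benzyloxy group, while the para carbon cannot reach the acyl carbon. The Z geometry is set in steps 4 and 5, and any E isomer should equilibrate through the SnCl4-complexed push–pull system, in which the C2–C3 bond has lost double-bond character; neutral chloride formation and the proton trap keep acid away from the chromene.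

Step 8
Reactants: 13 5,7-bis(benzyloxy)-3-[5-(benzyloxy)-2,2-dimethyl-2H-chromen-8-yl]-4H-chromen-4-one
Product: 14 sophoraisoflavone A, 5,7-dihydroxy-3-(5-hydroxy-2,2-dimethyl-2H-chromen-8-yl)-4H-chromen-4-one
Conditions: BCl3 (6 equiv), C6HMe5 (9 equiv), CH2Cl2, −78 °C; MeOH quench at −78 °C
Reagents that add atoms: none
Why: Lewis-acid cleavage of aryl benzyl ethers, with pentamethylbenzene as a non-basic scavenger that takes up the benzyl cations by Friedel–Crafts alkylation before they can alkylate rings A and B; no hydrogen is used, so the chromene olefin is not reduced.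

**Compound list**

1 | 4-(benzyloxy)-2-hydroxybenzaldehyde | O=Cc1ccc(OCc2ccccc2)cc1O | starting material
2 | 3-chloro-3-methylbut-1-yne | CC(C)(Cl)C#C | starting material
3 | 4-(benzyloxy)-2-[(2-methylbut-3-yn-2-yl)oxy]benzaldehyde | O=Cc1ccc(OCc2ccccc2)cc1OC(C)(C)C#C | intermediate
4 | 4-(benzyloxy)-2-hydroxy-3-(3-methylbuta-1,2-dien-1-yl)benzaldehyde | O=Cc1ccc(OCc2ccccc2)c(C=C=C(C)C)c1O | intermediate (not isolated)
5 | 5-(benzyloxy)-2,2-dimethyl-2H-chromene-8-carbaldehyde | CC1(C)C=Cc2c(OCc3ccccc3)ccc(C=O)c2O1 | intermediate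
6 | ethyl diazoacetate | CCOC(=O)C=[N+]=[N-] | starting material
7 | ethyl (Z)-2-[5-(benzyloxy)-2,2-dimethyl-2H-chromen-8-yl]-3-hydroxyprop-2-enoate | CCOC(=O)/C(=C\O)c1ccc(OCc2ccccc2)c2C=CC(C)(C)Oc12 | intermediate
8 | ethyl (Z)-2-[5-(benzyloxy)-2,2-dimethyl-2H-chromen-8-yl]-3-[(4-methylbenzenesulfonyl)oxy]prop-2-enoate | CCOC(=O)/C(=C\OS(=O)(=O)c1ccc(C)cc1)c1ccc(OCc2ccccc2)c2C=CC(C)(C)Oc12 | intermediate
9 | 3,5-bis(benzyloxy)phenol | Oc1cc(OCc2ccccc2)cc(OCc2ccccc2)c1 | starting material
10 | ethyl (Z)-3-[3,5-bis(benzyloxy)phenoxy]-2-[5-(benzyloxy)-2,2-dimethyl-2H-chromen-8-yl]prop-2-enoate | CCOC(=O)/C(=C\Oc1cc(OCc2ccccc2)cc(OCc2ccccc2)c1)c1ccc(OCc2ccccc2)c2C=CC(C)(C)Oc12 | intermediate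
11 | (Z)-3-[3,5-bis(benzyloxy)phenoxy]-2-[5-(benzyloxy)-2,2-dimethyl-2H-chromen-8-yl]prop-2-enoic acid | OC(=O)/C(=C\Oc1cc(OCc2ccccc2)cc(OCc2ccccc2)c1)c1ccc(OCc2ccccc2)c2C=CC(C)(C)Oc12 | intermediate
12 | (Z)-3-[3,5-bis(benzyloxy)phenoxy]-2-[5-(benzyloxy)-2,2-dimethyl-2H-chromen-8-yl]prop-2-enoyl chloride | ClC(=O)/C(=C\Oc1cc(OCc2ccccc2)cc(OCc2ccccc2)c1)c1ccc(OCc2ccccc2)c2C=CC(C)(C)Oc12 | intermediate (not isolated)
13 | 5,7-bis(benzyloxy)-3-[5-(benzyloxy)-2,2-dimethyl-2H-chromen-8-yl]-4H-chromen-4-one | O=c1c(-c2ccc(OCc3ccccc3)c3C=CC(C)(C)Oc23)coc2cc(OCc3ccccc3)cc(OCc3ccccc3)c12 | intermediate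
14 | sophoraisoflavone A, 5,7-dihydroxy-3-(5-hydroxy-2,2-dimethyl-2H-chromen-8-yl)-4H-chromen-4-one | CC1(C)C=Cc2c(O)ccc(-c3coc4cc(O)cc(O)c4c3=O)c2O1 | target

**Totals**

Total step count: 8. Longest linear sequence: 8 steps (1 to 14); phenol 9 enters at step 5.

**Steps most likely to fail**

Step 7 (ring closure). The activated acyl carbon may be captured by the chromene oxygen of ring B, which sits on the carbon next to the point of attachment; this would close a five-membered lactone with loss of the tertiary allylic carbon. The acid chloride may also decompose before any E isomer has equilibrated. Loss of the benzyl ether next to the new carbonyl under SnCl4 would be harmless, since step 8 removes it anyway. The fallback is the deoxybenzoin route, which closes ring C at O1–C2 with a one-carbon unit. It sets out from 7 and returns at 13.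
- Aqueous NaOH in EtOH at 60 °C, then acidification, should cleave the formyl group as formate and hydrolyse the ester to 2-[5-(benzyloxy)-2,2-dimethyl-2H-chromen-8-yl]acetic acid F1.
- Trifluoroacetic anhydride in CH2Cl2 at 0 °C should turn F1 into its mixed anhydride, which acylates 1,3,5-tris(benzyloxy)benzene F2 to 2-[5-(benzyloxy)-2,2-dimethyl-2H-chromen-8-yl]-1-[2,4,6-tris(benzyloxy)phenyl]ethan-1-one F3.
- MgBr2·OEt2 in toluene/Et2O should remove one benzyl group ortho to the ketone by chelation, giving 1-[2,4-bis(benzyloxy)-6-hydroxyphenyl]-2-[5-(benzyloxy)-2,2-dimethyl-2H-chromen-8-yl]ethan-1-one F4.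
- N,N-dimethylformamide dimethyl acetal in toluene at 90 °C should form the enaminone of F4 and close the pyranone to 13.

Step 5 (vinyl ether formation). The phenoxide may attack sulfur of the tosylate instead of the β-carbon, which transfers the sulfonyl group and returns the enolate of 7; slow substitution may also let the geometry drift. The fallback replaces the sulfonate, which has two electrophilic sites, by a vinyl chloride that can only be attacked at carbon. It sets out from 7 and returns at 10.
- Ph3PCl2 and Et3N in CH2Cl2 at 0 °C should convert the enol into ethyl (Z)-2-[5-(benzyloxy)-2,2-dimethyl-2H-chromen-8-yl]-3-chloroprop-2-enoate F5.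
- Phenol 9 with K2CO3 in DMF at rt should displace chloride from F5 by addition–elimination to give 10.

Step 8 (debenzylation). BCl3 may ionise the tertiary allylic C2–O1 bond of the chromene, or the acid released may protonate its olefin, and the resulting cation may be captured by the scavenger. The fallback accepts loss of the olefin and restores it afterwards. It sets out from 13 and returns at 14.
- H2 (1 atm) over Pd/C in EtOAc/MeOH should cleave the three benzyl ethers and saturate the chromene olefin, giving 5,7-dihydroxy-3-(5-hydroxy-2,2-dimethyl-3,4-dihydro-2H-chromen-8-yl)-4H-chromen-4-one F6.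
- DDQ in 1,4-dioxane at reflux should dehydrogenate the chroman F6 at C3–C4 (hydride abstraction from the benzylic carbon ortho to the free hydroxyl), the usual way of making 2,2-dimethylchromenes from chromans, to give 14.

**Further compounds**

F1 | step 7 | 2-[5-(benzyloxy)-2,2-dimethyl-2H-chromen-8-yl]acetic acid | OC(=O)Cc1ccc(OCc2ccccc2)c2C=CC(C)(C)Oc12
F2 | step 7 | 1,3,5-tris(benzyloxy)benzene | c1(OCc2ccccc2)cc(OCc2ccccc2)cc(OCc2ccccc2)c1
F3 | step 7 | 2-[5-(benzyloxy)-2,2-dimethyl-2H-chromen-8-yl]-1-[2,4,6-tris(benzyloxy)phenyl]ethan-1-one | O=C(Cc1ccc(OCc2ccccc2)c2C=CC(C)(C)Oc12)c1c(OCc2ccccc2)cc(OCc2ccccc2)cc1OCc1ccccc1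
F4 | step 7 | 1-[2,4-bis(benzyloxy)-6-hydroxyphenyl]-2-[5-(benzyloxy)-2,2-dimethyl-2H-chromen-8-yl]ethan-1-one | O=C(Cc1ccc(OCc2ccccc2)c2C=CC(C)(C)Oc12)c1c(O)cc(OCc2ccccc2)cc1OCc1ccccc1
F5 | step 5 | ethyl (Z)-2-[5-(benzyloxy)-2,2-dimethyl-2H-chromen-8-yl]-3-chloroprop-2-enoate | CCOC(=O)/C(=C\Cl)c1ccc(OCc2ccccc2)c2C=CC(C)(C)Oc12
F6 | step 8 | 5,7-dihydroxy-3-(5-hydroxy-2,2-dimethyl-3,4-dihydro-2H-chromen-8-yl)-4H-chromen-4-one | CC1(C)CCc2c(O)ccc(-c3coc4cc(O)cc(O)c4c3=O)c2O1
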